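Plan
- Retrosynthesis: the C5–alkenyl bond of ring A is cut first (aryl triflate plus (E)-alkenylboronate). The O1–C2 and C3a–C3 bonds of the dihydrofuran ring are then cut together, leaving 1,4-benzoquinone and an (E)-3,4,5-trimethoxycinnamyl silyl ether.
- Enabling feature: O1 and C5 are para on ring A, so ring A is a masked 1,4-benzoquinone whose second oxygen later serves as the triflate handle at C5. C2 is benzylic to the trimethoxyphenyl ring (4-OMe para), so the C2=C3 alkene is a polarised styrene, nucleophilic at C3 and cation-stabilising at C2.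
- Forward: cinnamate to cinnamyl alcohol to silyl ether; a catalytic asymmetric formal [3+2] annulation with benzoquinone builds the dihydrofuran ring onto ring A in one step; triflation, Suzuki–Miyaura coupling and desilylation install the (E)-hydroxypropenyl chain.
- Stereochemistry: C3 comes from the chiral oxazaborolidinium catalyst (enantioface of the alkene), C2 from C3 by trans ring closure; both E-alkenes come from the starting cinnamate and the boronate.

Key step: step 3

Assumption: compounds 1, 4 and 7 are taken as commercial. The sense of induction in step 3 is not derived rigorously here; the catalyst (from diphenylprolinol) is used as the enantiomer that delivers the drawn configuration with this alkene.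

Step 1
Reactants: 1 methyl (E)-3-(3,4,5-trimethoxyphenyl)prop-2-enoate
Product: 2 (E)-3-(3,4,5-trimethoxyphenyl)prop-2-en-1-ol
Conditions: i-Bu2AlH (2.5 equiv), CH2Cl2, −78 → 0 °C; aq. potassium sodium tartrate
Reagents that add atoms: none
Why: 1,2-reduction of a conjugated ester by diisobutylaluminium hydride at low temperature is a standard route to (E)-cinnamyl alcohols and leaves the alkene geometry and the aryl methyl ethers untouched.

Step 2
Reactants: 2 (E)-3-(3,4,5-trimethoxyphenyl)prop-2-en-1-ol
Product: 3 tert-butyl(diphenyl){[(E)-3-(3,4,5-trimethoxyphenyl)prop-2-en-1-yl]oxy}silane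
Conditions: TBDPSCl, imidazole, CH2Cl2, 0 °C → rt
Reagents that add atoms: tert-butyl(chloro)diphenylsilane, CC(C)(C)[Si](Cl)(c1ccccc1)c1ccccc1
Why: imidazole-mediated O-silylation of the primary alcohol; the bulky, weakly basic diphenylsilyl ether is chosen to withstand the strong acid catalyst of step 3.

Step 3
Reactants: 3 tert-butyl(diphenyl){[(E)-3-(3,4,5-trimethoxyphenyl)prop-2-en-1-yl]oxy}silane; 4 1,4-benzoquinone (1.5 equiv)
Product: 5 (2R,3S)-3-{[(tert-butyldiphenylsilyl)oxy]methyl}-2-(3,4,5-trimethoxyphenyl)-2,3-dihydro-1-benzofuran-5-ol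
Conditions: 3,3-diphenyl-1-(2-methylphenyl)tetrahydro-1H,3H-pyrrolo[1,2-c][1,3,2]oxazaborole (20 mol %; the antipode that furnishes the (2R,3S) product), HNTf2 (18 mol %), CH2Cl2, −78 → −20 °C; Et3N quench
Reagents that add atoms: none
Why: Proposed new method: the N-protonated oxazaborolidine should bind one carbonyl oxygen of 4 (lone pair syn to the vinylic C–H, quinone lying over a catalyst phenyl group), so that C3 of alkene 3 attacks the exposed face of the activated quinone CH, the benzylic cation at C2 (stabilised by the 4-methoxy group) is trapped by the neighbouring uncomplexed carbonyl oxygen, and the σ-complex loses its ring proton to aromatise to the 5-hydroxy-2,3-dihydrobenzofuran. The closest known reaction types are the oxazaborolidinium-catalysed enantioselective [3+2] annulation of a methoxybenzoquinone with a cyclic enol ether and the Lewis acid-promoted (also chiral titanium diolate-promoted) [3+2] annulation of alkoxybenzoquinones with (E)-propenylarenes; new here is the pairing of the parent, non-chelating quinone with a styrenyl allyl ether under this catalyst. The dihydrofuran ring closes as a stepwise polar formal [3+2] annulation, C3a–C3 bond first, then 5-exo-trig attack of the carbonyl oxygen on the benzylic cation. C3 is set by the catalyst in the C–C bond-forming event, because the alkene must lie over the O=C–CH unit of the shielded quinone with its aryl group endo and so presents one enantioface; C2 is set by C3, since the cation closes anti to the CH2OSi group and the C2–O bond can re-ionise under the acid, which makes the trans isomer both the kinetic and the thermodynamic product. The step needs O-closure to win over [2+2] and Diels–Alder adducts and the allylic ether not to ionise; the cation-stabilising trimethoxyphenyl group, the bulky silyl ether, the low temperature and the final warming (which should funnel any cyclobutane adduct to the same aromatic product without touching C3) are meant to secure this, and regioselectivity is no issue because the four CH positions of 4 are equivalent.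

Step 4
Reactants: 5 (2R,3S)-3-{[(tert-butyldiphenylsilyl)oxy]methyl}-2-(3,4,5-trimethoxyphenyl)-2,3-dihydro-1-benzofuran-5-ol
Product: 6 (2R,3S)-3-{[(tert-butyldiphenylsilyl)oxy]methyl}-2-(3,4,5-trimethoxyphenyl)-2,3-dihydro-1-benzofuran-5-yl trifluoromethanesulfonate
Conditions: PhNTf2 (1.2 equiv), Et3N, DMAP (cat.), CH2Cl2, 0 °C → rt
Reagents that add atoms: N-phenylbis(trifluoromethanesulfonimide), O=S(=O)(N(c1ccccc1)S(=O)(=O)C(F)(F)F)C(F)(F)F
Why: O-sulfonylation of the only free hydroxyl (the phenol) turns the former quinone oxygen into a cross-coupling handle without touching either stereocentre.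

Step 5
Reactants: 6 (2R,3S)-3-{[(tert-butyldiphenylsilyl)oxy]methyl}-2-(3,4,5-trimethoxyphenyl)-2,3-dihydro-1-benzofuran-5-yl trifluoromethanesulfonate; 7 tert-butyl(dimethyl){[(E)-3-(4,4,5,5-tetramethyl-1,3,2-dioxaborolan-2-yl)prop-2-en-1-yl]oxy}silane
Product: 8 (2R,3S)-5-[(E)-3-{[tert-butyl(dimethyl)silyl]oxy}prop-1-en-1-yl]-3-{[(tert-butyldiphenylsilyl)oxy]methyl}-2-(3,4,5-trimethoxyphenyl)-2,3-dihydro-1-benzofuran
Conditions: PdCl2(dppf)·CH2Cl2 (5 mol %; dppf = 1,1'-bis(diphenylphosphino)ferrocene), K3PO4 (3 equiv), 1,4-dioxane/H2O, 80 °C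
Reagents that add atoms: none
Why: Suzuki–Miyaura coupling, in which zerovalent palladium inserts into the aryl C–OTf bond and the (E)-alkenylboronate transfers with retention of geometry, under mildly basic conditions that leave both silyl ethers and both stereocentres untouched.

Step 6
Reactants: 8 (2R,3S)-5-[(E)-3-{[tert-butyl(dimethyl)silyl]oxy}prop-1-en-1-yl]-3-{[(tert-butyldiphenylsilyl)oxy]methyl}-2-(3,4,5-trimethoxyphenyl)-2,3-dihydro-1-benzofuran
Product: 9 (E)-3-[(2R,3S)-3-(hydroxymethyl)-2-(3,4,5-trimethoxyphenyl)-2,3-dihydro-1-benzofuran-5-yl]prop-2-en-1-ol (CNP0077408.1)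
Conditions: n-Bu4NF (3 equiv), THF, 0 °C → rt
Reagents that add atoms: none
Why: fluoride-mediated desilylation should cleave both silyl ethers under non-acidic conditions that spare the acid-sensitive benzylic C2–O bond and the electron-rich allylic alcohol.

Compound list
1 | methyl (E)-3-(3,4,5-trimethoxyphenyl)prop-2-enoate | COC(=O)/C=C/c1cc(OC)c(OC)c(OC)c1 | starting material
2 | (E)-3-(3,4,5-trimethoxyphenyl)prop-2-en-1-ol | OC/C=C/c1cc(OC)c(OC)c(OC)c1 | intermediate
3 | tert-butyl(diphenyl){[(E)-3-(3,4,5-trimethoxyphenyl)prop-2-en-1-yl]oxy}silane | CC(C)(C)[Si](OC/C=C/c1cc(OC)c(OC)c(OC)c1)(c2ccccc2)c3ccccc3 | intermediate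
4 | 1,4-benzoquinone | O=C1C=CC(=O)C=C1 | starting material
5 | (2R,3S)-3-{[(tert-butyldiphenylsilyl)oxy]methyl}-2-(3,4,5-trimethoxyphenyl)-2,3-dihydro-1-benzofuran-5-ol | COc1cc([C@@H]2Oc3ccc(O)cc3[C@H]2CO[Si](c4ccccc4)(c5ccccc5)C(C)(C)C)cc(OC)c1OC | intermediate
6 | (2R,3S)-3-{[(tert-butyldiphenylsilyl)oxy]methyl}-2-(3,4,5-trimethoxyphenyl)-2,3-dihydro-1-benzofuran-5-yl trifluoromethanesulfonate | COc1cc([C@@H]2Oc3ccc(OS(=O)(=O)C(F)(F)F)cc3[C@H]2CO[Si](c4ccccc4)(c5ccccc5)C(C)(C)C)cc(OC)c1OC | intermediate
7 | tert-butyl(dimethyl){[(E)-3-(4,4,5,5-tetramethyl-1,3,2-dioxaborolan-2-yl)prop-2-en-1-yl]oxy}silane | CC(C)(C)[Si](C)(C)OC/C=C/B1OC(C)(C)C(C)(C)O1 | starting material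
8 | (2R,3S)-5-[(E)-3-{[tert-butyl(dimethyl)silyl]oxy}prop-1-en-1-yl]-3-{[(tert-butyldiphenylsilyl)oxy]methyl}-2-(3,4,5-trimethoxyphenyl)-2,3-dihydro-1-benzofuran | COc1cc([C@@H]2Oc3ccc(/C=C/CO[Si](C)(C)C(C)(C)C)cc3[C@H]2CO[Si](c4ccccc4)(c5ccccc5)C(C)(C)C)cc(OC)c1OC | intermediate
9 | (E)-3-[(2R,3S)-3-(hydroxymethyl)-2-(3,4,5-trimethoxyphenyl)-2,3-dihydro-1-benzofuran-5-yl]prop-2-en-1-ol | COc1cc([C@@H]2Oc3ccc(/C=C/CO)cc3[C@H]2CO)cc(OC)c1OC | target

Total step count: 6. Longest linear sequence: 6 steps (from 1).

Steps most likely to fail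

Step 3 (proposed new method). A quinone held at a single point may give poor facial discrimination, and cyclobutane formation, oligomerisation of the alkene or ionisation of the allylic ether may outrun the annulation. The fallback uses known reaction types and builds the ring stepwise. It sets out from benzoquinone 4: enamine-catalysed asymmetric α-arylation of purchased 3-(tert-butyldiphenylsilyloxy)propanal should give the lactol (3S)-3-{[(tert-butyldiphenylsilyl)oxy]methyl}-2,3-dihydro-1-benzofuran-2,5-diol F1 as an anomeric mixture. The catalyst is 2-{bis[3,5-bis(trifluoromethyl)phenyl](trimethylsilyloxy)methyl}pyrrolidine in the enantiomeric series that gives the (S) centre, in EtOH/H2O at −20 °C. Addition of purchased 3,4,5-trimethoxyphenylmagnesium bromide (excess, THF, −78 → 0 °C) to the open hydroxy-aldehyde form should give 2-[(2S)-3-{[(tert-butyldiphenylsilyl)oxy]}-1-hydroxy-1-(3,4,5-trimethoxyphenyl)propan-2-yl]benzene-1,4-diol F2 as a mixture of carbinol epimers. Acid-catalysed cyclodehydration (p-TsOH cat., CH2Cl2, 0 °C) through the trimethoxybenzyl cation should close the ring trans to the C3 substituent and return to phenol 5. C3 would then come from the amine catalyst and C2 again from C3.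

Step 5. Oxidative addition into the electron-rich aryl triflate may be slow, so that hydrolysis of the triflate back to the phenol or protodeboronation of the alkenylboronate competes. The fallback sets out from triflate 6: a Heck reaction with methyl acrylate (Pd(OAc)2, 1,3-bis(diphenylphosphino)propane, Et3N, DMF, 90 °C) should give methyl (E)-3-[(2R,3S)-3-{[(tert-butyldiphenylsilyl)oxy]methyl}-2-(3,4,5-trimethoxyphenyl)-2,3-dihydro-1-benzofuran-5-yl]prop-2-enoate F3. Reduction with i-Bu2AlH (CH2Cl2, −78 °C) should give (E)-3-[(2R,3S)-3-{[(tert-butyldiphenylsilyl)oxy]methyl}-2-(3,4,5-trimethoxyphenyl)-2,3-dihydro-1-benzofuran-5-yl]prop-2-en-1-ol F4, and n-Bu4NF in THF then leads to target 9.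

Step 6. The hindered diphenylsilyl ether may cleave incompletely beside the fast-cleaving dimethylsilyl ether, or the electron-rich allylic alcohol may degrade on long exposure to basic fluoride. The fallback moves the deprotection ahead of the coupling and sets out from triflate 6: HF·pyridine (THF, 0 °C → rt) should give (2R,3S)-3-(hydroxymethyl)-2-(3,4,5-trimethoxyphenyl)-2,3-dihydro-1-benzofuran-5-yl trifluoromethanesulfonate F5. Stille coupling with purchased (E)-3-(tributylstannyl)prop-2-en-1-ol (Pd(PPh3)4, LiCl, 1,4-dioxane, 90 °C) should then give target 9 directly, with no fluoride step at the end.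

Further compounds
F1 | step 3 | (3S)-3-{[(tert-butyldiphenylsilyl)oxy]methyl}-2,3-dihydro-1-benzofuran-2,5-diol | OC1Oc2ccc(O)cc2[C@H]1CO[Si](c3ccccc3)(c4ccccc4)C(C)(C)C
F2 | step 3 | 2-[(2S)-3-{[(tert-butyldiphenylsilyl)oxy]}-1-hydroxy-1-(3,4,5-trimethoxyphenyl)propan-2-yl]benzene-1,4-diol | COc1cc(C(O)[C@H](CO[Si](c2ccccc2)(c3ccccc3)C(C)(C)C)c4cc(O)ccc4O)cc(OC)c1OC
F3 | step 5 | methyl (E)-3-[(2R,3S)-3-{[(tert-butyldiphenylsilyl)oxy]methyl}-2-(3,4,5-trimethoxyphenyl)-2,3-dihydro-1-benzofuran-5-yl]prop-2-enoate | COc1cc([C@@H]2Oc3ccc(/C=C/C(=O)OC)cc3[C@H]2CO[Si](c4ccccc4)(c5ccccc5)C(C)(C)C)cc(OC)c1OC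
F4 | step 5 | (E)-3-[(2R,3S)-3-{[(tert-butyldiphenylsilyl)oxy]methyl}-2-(3,4,5-trimethoxyphenyl)-2,3-dihydro-1-benzofuran-5-yl]prop-2-en-1-ol | COc1cc([C@@H]2Oc3ccc(/C=C/CO)cc3[C@H]2CO[Si](c4ccccc4)(c5ccccc5)C(C)(C)C)cc(OC)c1OC
F5 | step 6 | (2R,3S)-3-(hydroxymethyl)-2-(3,4,5-trimethoxyphenyl)-2,3-dihydro-1-benzofuran-5-yl trifluoromethanesulfonate | COc1cc([C@@H]2Oc3ccc(OS(=O)(=O)C(F)(F)F)cc3[C@H]2CO)cc(OC)c1OC
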